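**Plan**

1. Numbering (daucane): C1 = quaternary C(CH3), C2/C3 = the CH2 groups of ring A (five-membered), C4 = C(OH)iPr, C5 = ring-fusion CH, C6 = CH–OBz, C7, C8/C9 = epoxide carbons, C10; ring B is the seven-membered ring.
2. Retrosynthesis: the benzoate, the isopropyl group (back to a C4 ketone, itself from C4=CH2) and the epoxide are removed. Ring A of the resulting trans-fused methylenehydroazulene is then cut at C2–C3 and at the fusion bond C5–C1; because C5–C1 also lies in ring B, this [3+2] cut opens both rings to one acyclic chain.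
3. Enabling feature: C3–C4–C5 of ring A, with the oxygen-bearing C4 at its centre, is a masked trimethylenemethane (C4=CH2 stands for C4=O). C1(CH3)–C2 is the two-carbon partner, activated as a β-methyl vinyl sulfone, and the (Z)-C8=C9 alkene of ring B folds the tether.
4. Forward: but-2-yn-1-ol gives a (Z)-vinyl iodide that is joined to methyl (S)-glycidate (C7–C8). Carboalumination, iodination and sulfinate coupling build the vinyl sulfone; a Nozaki–Hiyama–Kishi coupling and acetylation install the silylmethylallyl acetate.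
5. The palladium-catalysed cycloaddition closes ring B, then ring A, in one operation. Desulfonylation, epoxidation, ozonolysis, isopropyl addition, desilylation and benzoylation finish the route.
6. Stereochemistry: C6 comes from methyl (S)-glycidate. C5 and C1 are set in the key step under control of C6. The epoxide forms on the convex α face, and the isopropyl group adds to the C4 ketone anti to the angular methyl.

Key step: step 12

Remarks: 18 and 19 are epimer mixtures at the carbinol/acetoxy carbon and 20 at the sulfonyl carbon; these centres are lost later, so their SMILES leave them undefined. Names of bicyclic compounds use azulene locants (C1→8a, C2→1, C3→2, C4→3, C5→3a, C6→4, C7→5, C8→6, C9→7, C10→8).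

**Route**

Step 1
Reactants: 1 but-2-yn-1-ol
Product: 3 (Z)-3-iodobut-2-en-1-ol, via cyclic alkenylaluminate 2 (not isolated)
Conditions: NaAlH2(OCH2CH2OCH3)2, THF, 0 °C to rt; then I2, THF, −78 to 0 °C
Reagents that add atoms: iodine, II
Why: Hydroxyl-directed trans-hydroalumination of the propargylic alcohol and iodinolysis of the C–Al bond with retention should give the (Z)-iodide, which fixes the cis relation of C7 and C10 across the later ring B alkene.

Step 2
Reactants: 3 (Z)-3-iodobut-2-en-1-ol
Product: 4 (Z)-1-bromo-3-iodobut-2-ene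
Conditions: PBr3, Et2O, 0 °C
Reagents that add atoms: phosphorus tribromide, BrP(Br)Br
Why: Conversion of the primary allylic alcohol into the bromide (SN2 on the phosphite ester) should leave the alkene geometry and the vinyl iodide untouched.

Step 3
Reactants: 4 (Z)-1-bromo-3-iodobut-2-ene; 5 ethynyltrimethylsilane
Product: 6 (Z)-(5-iodohex-4-en-1-yn-1-yl)trimethylsilane
Conditions: CuI (10 mol%), Bu4NI (10 mol%), K2CO3, DMF, rt
Reagents that add atoms: none
Why: Copper-catalysed SN2 coupling of a terminal alkyne with an allylic bromide should give the skipped enyne and forms the C10–C1 bond; the vinyl iodide does not couple with the copper acetylide at room temperature.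

Step 4
Reactants: 6 (Z)-(5-iodohex-4-en-1-yn-1-yl)trimethylsilane; 7 methyl (2S)-oxirane-2-carboxylate (methyl (S)-glycidate)
Product: 10 methyl (2S,4Z)-2-hydroxy-4-methyl-8-(trimethylsilyl)oct-4-en-7-ynoate, via alkenyllithium 8 (not isolated), via alkenylmagnesium bromide 9 (not isolated)
Conditions: t-BuLi (2 equiv), Et2O, −78 °C; MgBr2·OEt2; CuI (10 mol%), then 7, THF, −40 °C; aqueous NH4Cl
Reagents that add atoms: none
Why: Iodine–lithium exchange with retention of geometry, transmetalation to magnesium and copper-catalysed SN2 opening of the glycidate at its CH2 terminus should form the C7–C8 bond; the C6 stereocentre is taken over unchanged from the chiral pool epoxide.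

Step 5
Reactants: 10 methyl (2S,4Z)-2-hydroxy-4-methyl-8-(trimethylsilyl)oct-4-en-7-ynoate
Product: 11 methyl (2S,4Z)-2-[(tert-butyldimethylsilyl)oxy]-4-methyl-8-(trimethylsilyl)oct-4-en-7-ynoate
Conditions: TBSOTf, 2,6-lutidine, CH2Cl2, −78 to 0 °C
Reagents that add atoms: tert-butyldimethylsilyl trifluoromethanesulfonate, CC(C)(C)[Si](C)(C)OS(=O)(=O)C(F)(F)F
Why: O-Silylation of the secondary alcohol gives a C6 ether that is not a leaving group next to the later carbanionic donor carbon and should survive all steps up to step 17.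

Step 6
Reactants: 11 methyl (2S,4Z)-2-[(tert-butyldimethylsilyl)oxy]-4-methyl-8-(trimethylsilyl)oct-4-en-7-ynoate
Product: 12 methyl (2S,4Z)-2-[(tert-butyldimethylsilyl)oxy]-4-methyloct-4-en-7-ynoate
Conditions: K2CO3 (cat.), MeOH, 0 °C
Reagents that add atoms: none
Why: Carbonate-catalysed methanolysis of the alkynyl C–Si bond should free the terminal alkyne, while the O-silyl ether and the methyl ester stay intact at 0 °C.

Step 7
Reactants: 12 methyl (2S,4Z)-2-[(tert-butyldimethylsilyl)oxy]-4-methyloct-4-en-7-ynoate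
Product: 14 methyl (2S,4Z,7E)-2-[(tert-butyldimethylsilyl)oxy]-8-iodo-4,7-dimethylocta-4,7-dienoate, via alkenylalane 13 (not isolated)
Conditions: Me3Al, (C5H5)2ZrCl2 (20 mol%), H2O (1 equiv), CH2Cl2, −23 °C; then I2, THF, −23 to 0 °C
Reagents that add atoms: trimethylaluminium, C[Al](C)C; iodine, II
Why: Zirconium-catalysed syn-carboalumination of the terminal alkyne (Negishi carboalumination) places the methyl group on C1 and aluminium on C2, and iodinolysis with retention should give the (E)-vinyl iodide.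

Step 8
Reactants: 14 methyl (2S,4Z,7E)-2-[(tert-butyldimethylsilyl)oxy]-8-iodo-4,7-dimethylocta-4,7-dienoate
Product: 15 methyl (2S,4Z,7E)-2-[(tert-butyldimethylsilyl)oxy]-4,7-dimethyl-8-(phenylsulfonyl)octa-4,7-dienoate
Conditions: PhSO2Na, CuI (10 mol%), sodium L-prolinate (20 mol%), DMSO, 80 °C
Reagents that add atoms: sodium benzenesulfinate, [Na+].[O-]S(=O)c1ccccc1
Why: Copper-catalysed C–S cross-coupling of the vinyl iodide with the sulfinate, with retention of geometry, should give the β-methyl vinyl sulfone that serves as the activated two-carbon partner.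

Step 9
Reactants: 15 methyl (2S,4Z,7E)-2-[(tert-butyldimethylsilyl)oxy]-4,7-dimethyl-8-(phenylsulfonyl)octa-4,7-dienoate
Product: 16 (2S,4Z,7E)-2-[(tert-butyldimethylsilyl)oxy]-4,7-dimethyl-8-(phenylsulfonyl)octa-4,7-dienal
Conditions: iBu2AlH (1.1 equiv), CH2Cl2, −78 °C; aqueous potassium sodium tartrate
Reagents that add atoms: none
Why: Partial reduction of the α-silyloxy methyl ester at −78 °C should stop at the aldehyde through the stable tetrahedral aluminium acetal; the vinyl sulfone is not reduced at this temperature.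

Step 10
Reactants: 16 (2S,4Z,7E)-2-[(tert-butyldimethylsilyl)oxy]-4,7-dimethyl-8-(phenylsulfonyl)octa-4,7-dienal; 17 (2-bromoprop-2-en-1-yl)trimethylsilane
Product: 18 (4S,6Z,9E)-4-[(tert-butyldimethylsilyl)oxy]-6,9-dimethyl-10-(phenylsulfonyl)-2-[(trimethylsilyl)methyl]deca-1,6,9-trien-3-ol (C3 epimers)
Conditions: CrCl2 (4 equiv), NiCl2 (2 mol%), DMF, rt
Reagents that add atoms: none
Why: The Nozaki–Hiyama–Kishi coupling is chemoselective for the aldehyde and non-basic, so the vinyl sulfone and C6 are not touched; the new carbinol centre forms as a mixture that converges in step 12.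

Step 11
Reactants: 18 (4S,6Z,9E)-4-[(tert-butyldimethylsilyl)oxy]-6,9-dimethyl-10-(phenylsulfonyl)-2-[(trimethylsilyl)methyl]deca-1,6,9-trien-3-ol
Product: 19 (4S,6Z,9E)-4-[(tert-butyldimethylsilyl)oxy]-6,9-dimethyl-10-(phenylsulfonyl)-2-[(trimethylsilyl)methyl]deca-1,6,9-trien-3-yl acetate (C3 epimers)
Conditions: Ac2O, Et3N, DMAP (cat.), CH2Cl2, rt
Reagents that add atoms: acetic anhydride, CC(=O)OC(C)=O
Why: DMAP-catalysed acylation of the secondary allylic alcohol gives the allylic acetate that acts as leaving group and as internal desilylating agent in the next step.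

Step 12
Reactants: 19 (4S,6Z,9E)-4-[(tert-butyldimethylsilyl)oxy]-6,9-dimethyl-10-(phenylsulfonyl)-2-[(trimethylsilyl)methyl]deca-1,6,9-trien-3-yl acetate
Product: 20 tert-butyl{[(3aS,4S,8aR)-6,8a-dimethyl-3-methylidene-1-(phenylsulfonyl)-1,2,3,3a,4,5,8,8a-octahydroazulen-4-yl]oxy}dimethylsilane (epimers at the sulfonyl carbon)
Conditions: Pd(OAc)2 (10 mol%), P(OiPr)3 (60 mol%), Me3SnOAc (10 mol%), dioxane (0.005 M), 100 °C
Reagents that add atoms: none
Why: Zerovalent palladium ionises the allylic acetate, acetate removes the silyl group, and the zwitterionic trimethylenemethane–palladium complex adds through its substituted terminus C5 to the β-carbon C1 of the vinyl sulfone, after which the α-sulfonyl carbanion at C2 collapses onto the π-allylpalladium terminus C3. The closest known reaction type is the intramolecular palladium-catalysed trimethylenemethane [3+2] cycloaddition onto vinyl sulfones that gives perhydroazulenes. Ring B closes by a 7-exo-trig Michael addition, helped by the (Z)-C8=C9 alkene that holds C7 and C10 cis, and ring A by a 5-exo allylic alkylation of the stabilised carbanion. C5 is controlled by the silyloxy-bearing C6 through allylic 1,3-strain (C6–H lies in the plane of the donor and C1 enters anti to the OTBS group); C1 is controlled by a chair-like cycloheptene transition state in which the larger sulfonylmethylene arm is pseudo-equatorial and the methyl pseudo-axial, which corresponds to the trans ring fusion. The step needs regioselectivity (secured by the tether and by the preference of the substituted terminus to attack first), C–C bond formation in preference to proton transfer from C10–H (acetate as leaving group, no added base, high dilution) and diastereoselectivity at C5 and C1 (secured by C6 as argued).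

Step 13
Reactants: 20 tert-butyl{[(3aS,4S,8aR)-6,8a-dimethyl-3-methylidene-1-(phenylsulfonyl)-1,2,3,3a,4,5,8,8a-octahydroazulen-4-yl]oxy}dimethylsilane
Product: 21 tert-butyl{[(3aS,4S,8aR)-6,8a-dimethyl-3-methylidene-1,2,3,3a,4,5,8,8a-octahydroazulen-4-yl]oxy}dimethylsilane
Conditions: Na(Hg) (6% Na), Na2HPO4, MeOH–THF, −20 °C
Reagents that add atoms: none
Why: Reductive desulfonylation by electron transfer from the amalgam cleaves the C2–S bond and protonation gives the C2 methylene; the isolated alkenes and the silyl ether are inert.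

Step 14
Reactants: 21 tert-butyl{[(3aS,4S,8aR)-6,8a-dimethyl-3-methylidene-1,2,3,3a,4,5,8,8a-octahydroazulen-4-yl]oxy}dimethylsilane
Product: 22 tert-butyl{[(3aS,4S,6R,7S,8aR)-6,7-epoxy-6,8a-dimethyl-3-methylidenedecahydroazulen-4-yl]oxy}dimethylsilane
Conditions: mCPBA (1.05 equiv), NaHCO3, CH2Cl2, −20 °C
Reagents that add atoms: 3-chloroperoxybenzoic acid, OOC(=O)c1cccc(Cl)c1
Why: The Prilezhaev epoxidation is chemoselective for the more electron-rich trisubstituted ring alkene over the exocyclic 1,1-disubstituted one, and should occur on the convex α face because the C6–C5–C1 bridge of the chair cycloheptene, with its axial angular methyl, shields the β face.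

Step 15
Reactants: 22 tert-butyl{[(3aS,4S,6R,7S,8aR)-6,7-epoxy-6,8a-dimethyl-3-methylidenedecahydroazulen-4-yl]oxy}dimethylsilane
Product: 24 (3aS,4S,6R,7S,8aR)-4-[(tert-butyldimethylsilyl)oxy]-6,7-epoxy-6,8a-dimethyloctahydroazulen-3(2H)-one, via ozonide 23 (not isolated)
Conditions: O3, CH2Cl2, −78 °C; then Me2S, −78 °C to rt
Reagents that add atoms: ozone, [O-][O+]=O
Why: Ozonolysis of the exocyclic methylene with reductive work-up unmasks the C4 ketone; the ring B alkene is already protected as the epoxide and C5 is not exposed to base.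

Step 16
Reactants: 24 (3aS,4S,6R,7S,8aR)-4-[(tert-butyldimethylsilyl)oxy]-6,7-epoxy-6,8a-dimethyloctahydroazulen-3(2H)-one
Product: 25 (3R,3aS,4S,6R,7S,8aR)-4-[(tert-butyldimethylsilyl)oxy]-6,7-epoxy-6,8a-dimethyl-3-(propan-2-yl)decahydroazulen-3-ol
Conditions: iPrMgCl, CeCl3, THF, −78 °C
Reagents that add atoms: isopropylmagnesium chloride, CC(C)[Mg]Cl
Why: 1,2-Addition of the weakly basic organocerium reagent to the cyclopentanone should occur from the α face, anti to the pseudo-axial angular methyl on C1 and to the C6 branch on C5, which sets C4 with β hydroxyl and α isopropyl.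

Step 17
Reactants: 25 (3R,3aS,4S,6R,7S,8aR)-4-[(tert-butyldimethylsilyl)oxy]-6,7-epoxy-6,8a-dimethyl-3-(propan-2-yl)decahydroazulen-3-ol
Product: 26 (3R,3aS,4S,6R,7S,8aR)-6,7-epoxy-6,8a-dimethyl-3-(propan-2-yl)decahydroazulene-3,4-diol
Conditions: Bu4NF, THF, 0 °C to rt
Reagents that add atoms: none
Why: Fluoride-induced cleavage of the secondary silyl ether liberates the C6 alcohol; the epoxide and the tertiary alcohol are stable to fluoride at this temperature.

Step 18
Reactants: 26 (3R,3aS,4S,6R,7S,8aR)-6,7-epoxy-6,8a-dimethyl-3-(propan-2-yl)decahydroazulene-3,4-diol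
Product: 27 (3R,3aS,4S,6R,7S,8aR)-6,7-epoxy-3-hydroxy-6,8a-dimethyl-3-(propan-2-yl)decahydroazulen-4-yl benzoate
Conditions: BzCl, Et3N, DMAP (cat.), CH2Cl2, 0 °C
Reagents that add atoms: benzoyl chloride, O=C(Cl)c1ccccc1
Why: DMAP-catalysed acylation is selective for the secondary C6 hydroxyl over the hindered tertiary C4 hydroxyl and should give the target.

**Compound list**

1 | but-2-yn-1-ol | CC#CCO | starting material
2 | sodium 2,2-bis(2-methoxyethoxy)-3-methyl-2,5-dihydro-1,2-oxaluminol-2-uide (cyclic alkenylaluminate, not isolated) | CC1=CCO[Al-]1(OCCOC)OCCOC.[Na+] | intermediate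
3 | (Z)-3-iodobut-2-en-1-ol | C/C(I)=C/CO | intermediate
4 | (Z)-1-bromo-3-iodobut-2-ene | C/C(I)=C/CBr | intermediate
5 | ethynyltrimethylsilane | C#C[Si](C)(C)C | starting material
6 | (Z)-(5-iodohex-4-en-1-yn-1-yl)trimethylsilane | C/C(I)=C/CC#C[Si](C)(C)C | intermediate
7 | methyl (2S)-oxirane-2-carboxylate (methyl (S)-glycidate) | COC(=O)[C@@H]1CO1 | starting material
8 | [6-(trimethylsilyl)hex-2-en-5-yn-2-yl]lithium, Li cis to the CH2 group (not isolated) | C/C([Li])=C/CC#C[Si](C)(C)C | intermediate
9 | bromo[(2Z)-6-(trimethylsilyl)hex-2-en-5-yn-2-yl]magnesium (not isolated) | C/C([Mg]Br)=C/CC#C[Si](C)(C)C | intermediate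
10 | methyl (2S,4Z)-2-hydroxy-4-methyl-8-(trimethylsilyl)oct-4-en-7-ynoate | COC(=O)[C@@H](O)C/C(C)=C\CC#C[Si](C)(C)C | intermediate
11 | methyl (2S,4Z)-2-[(tert-butyldimethylsilyl)oxy]-4-methyl-8-(trimethylsilyl)oct-4-en-7-ynoate | COC(=O)[C@@H](O[Si](C)(C)C(C)(C)C)C/C(C)=C\CC#C[Si](C)(C)C | intermediate
12 | methyl (2S,4Z)-2-[(tert-butyldimethylsilyl)oxy]-4-methyloct-4-en-7-ynoate | COC(=O)[C@@H](O[Si](C)(C)C(C)(C)C)C/C(C)=C\CC#C | intermediate
13 | methyl (2S,4Z,7E)-2-[(tert-butyldimethylsilyl)oxy]-8-(dimethylalumanyl)-4,7-dimethylocta-4,7-dienoate (not isolated) | COC(=O)[C@@H](O[Si](C)(C)C(C)(C)C)C/C(C)=C\C/C(C)=C/[Al](C)C | intermediate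
14 | methyl (2S,4Z,7E)-2-[(tert-butyldimethylsilyl)oxy]-8-iodo-4,7-dimethylocta-4,7-dienoate | COC(=O)[C@@H](O[Si](C)(C)C(C)(C)C)C/C(C)=C\C/C(C)=C/I | intermediate
15 | methyl (2S,4Z,7E)-2-[(tert-butyldimethylsilyl)oxy]-4,7-dimethyl-8-(phenylsulfonyl)octa-4,7-dienoate | COC(=O)[C@@H](O[Si](C)(C)C(C)(C)C)C/C(C)=C\C/C(C)=C/S(=O)(=O)c1ccccc1 | intermediate
16 | (2S,4Z,7E)-2-[(tert-butyldimethylsilyl)oxy]-4,7-dimethyl-8-(phenylsulfonyl)octa-4,7-dienal | O=C[C@@H](O[Si](C)(C)C(C)(C)C)C/C(C)=C\C/C(C)=C/S(=O)(=O)c1ccccc1 | intermediate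
17 | (2-bromoprop-2-en-1-yl)trimethylsilane | C=C(Br)C[Si](C)(C)C | starting material
18 | (4S,6Z,9E)-4-[(tert-butyldimethylsilyl)oxy]-6,9-dimethyl-10-(phenylsulfonyl)-2-[(trimethylsilyl)methyl]deca-1,6,9-trien-3-ol (C3 epimers) | C=C(C[Si](C)(C)C)C(O)[C@@H](O[Si](C)(C)C(C)(C)C)C/C(C)=C\C/C(C)=C/S(=O)(=O)c1ccccc1 | intermediate
19 | (4S,6Z,9E)-4-[(tert-butyldimethylsilyl)oxy]-6,9-dimethyl-10-(phenylsulfonyl)-2-[(trimethylsilyl)methyl]deca-1,6,9-trien-3-yl acetate (C3 epimers) | C=C(C[Si](C)(C)C)C(OC(C)=O)[C@@H](O[Si](C)(C)C(C)(C)C)C/C(C)=C\C/C(C)=C/S(=O)(=O)c1ccccc1 | intermediate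
20 | tert-butyl{[(3aS,4S,8aR)-6,8a-dimethyl-3-methylidene-1-(phenylsulfonyl)-1,2,3,3a,4,5,8,8a-octahydroazulen-4-yl]oxy}dimethylsilane (C1 epimers) | C=C1CC(S(=O)(=O)c3ccccc3)[C@]2(C)CC=C(C)C[C@H](O[Si](C)(C)C(C)(C)C)[C@H]21 | intermediate
21 | tert-butyl{[(3aS,4S,8aR)-6,8a-dimethyl-3-methylidene-1,2,3,3a,4,5,8,8a-octahydroazulen-4-yl]oxy}dimethylsilane | C=C1CC[C@]2(C)CC=C(C)C[C@H](O[Si](C)(C)C(C)(C)C)[C@H]21 | intermediate
22 | tert-butyl{[(3aS,4S,6R,7S,8aR)-6,7-epoxy-6,8a-dimethyl-3-methylidenedecahydroazulen-4-yl]oxy}dimethylsilane | C=C1CC[C@]2(C)C[C@@H]3O[C@]3(C)C[C@H](O[Si](C)(C)C(C)(C)C)[C@H]21 | intermediate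
23 | spiro-1,2,4-trioxolane (ozonide) of 22 at C3 of the azulene, (3aS,4S,6R,7S,8aR), spiro centre undefined (not isolated) | C1OOC2(O1)CC[C@]3(C)C[C@@H]4O[C@]4(C)C[C@H](O[Si](C)(C)C(C)(C)C)[C@H]32 | intermediate
24 | (3aS,4S,6R,7S,8aR)-4-[(tert-butyldimethylsilyl)oxy]-6,7-epoxy-6,8a-dimethyloctahydroazulen-3(2H)-one | O=C1CC[C@]2(C)C[C@@H]3O[C@]3(C)C[C@H](O[Si](C)(C)C(C)(C)C)[C@H]21 | intermediate
25 | (3R,3aS,4S,6R,7S,8aR)-4-[(tert-butyldimethylsilyl)oxy]-6,7-epoxy-6,8a-dimethyl-3-(propan-2-yl)decahydroazulen-3-ol | CC(C)[C@]1(O)CC[C@]2(C)C[C@@H]3O[C@]3(C)C[C@H](O[Si](C)(C)C(C)(C)C)[C@H]21 | intermediate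
26 | (3R,3aS,4S,6R,7S,8aR)-6,7-epoxy-6,8a-dimethyl-3-(propan-2-yl)decahydroazulene-3,4-diol | CC(C)[C@]1(O)CC[C@]2(C)C[C@@H]3O[C@]3(C)C[C@H](O)[C@H]21 | intermediate
27 | (3R,3aS,4S,6R,7S,8aR)-6,7-epoxy-3-hydroxy-6,8a-dimethyl-3-(propan-2-yl)decahydroazulen-4-yl benzoate | CC(C)[C@]1(O)CC[C@]2(C)C[C@@H]3O[C@]3(C)C[C@H](OC(=O)c3ccccc3)[C@H]21 | target

**Totals**

Total step count: 18. Longest linear sequence: 18 steps (from but-2-yn-1-ol; 5, 7 and 17 are purchased).

**Steps most likely to fail**

1. Step 12. Attack of the donor terminus on the fully substituted acceptor carbon may be slow, so that the basic zwitterion takes a proton from the doubly allylic C10 methylene; closure may also pass through the transition state that leads to the cis ring fusion. The fallback sets out from aldehyde 16. A Wittig reaction with cyclopropylidenetriphenylphosphorane (cyclopropyltriphenylphosphonium bromide, KN(SiMe3)2, THF, −78 to 0 °C) would give tert-butyl{[(2S,4Z,7E)-1-cyclopropylidene-4,7-dimethyl-8-(phenylsulfonyl)octa-4,7-dien-2-yl]oxy}dimethylsilane F1. A palladium-catalysed intramolecular alkylidenecyclopropane–alkene [3+2] cycloaddition (Pd2(dba)3, P(OiPr)3, dioxane, 100 °C) runs through oxidative addition into the strained ring and carbopalladation, with no free carbanion and no acetate, and would return to the route at 20.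

2. Step 8. At 80 °C in DMSO the sulfinate or the prolinate may deprotonate the doubly allylic methylene and move the new double bond out of conjugation with the sulfone, or the coupling may stall. The fallback sets out from vinyl iodide 14. Carbon–sulfur coupling at the sulfide oxidation level with benzenethiol (Pd2(dba)3, Xantphos, iPr2NEt, dioxane, rt to 50 °C) would give methyl (2S,4Z,7E)-2-[(tert-butyldimethylsilyl)oxy]-4,7-dimethyl-8-(phenylsulfanyl)octa-4,7-dienoate F2, which carries no acidifying group. Chemoselective oxidation at sulfur under neutral conditions ((NH4)6Mo7O24 cat., H2O2, EtOH, 0 °C) would then return to the route at 15.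

3. Step 16. The branched nucleophile may act as a base or as a hydride donor toward the hindered ketone (enolisation toward C5 with loss of the silyloxy group, or reduction) in place of addition. The fallback sets out from ketone 24. Addition of isopropenylmagnesium bromide with CeCl3 (THF, −78 °C), a smaller sp2 nucleophile without β-hydrogen, from the same α face would give (3S,3aS,4S,6R,7S,8aR)-4-[(tert-butyldimethylsilyl)oxy]-6,7-epoxy-6,8a-dimethyl-3-(prop-1-en-2-yl)decahydroazulen-3-ol F3. Hydrogenation of its 1,1-disubstituted alkene (H2, RhCl(PPh3)3, benzene, rt) would return to the route at 25.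

**Further compounds**

F1 | step 12 | tert-butyl{[(2S,4Z,7E)-1-cyclopropylidene-4,7-dimethyl-8-(phenylsulfonyl)octa-4,7-dien-2-yl]oxy}dimethylsilane | C1CC1=C[C@@H](O[Si](C)(C)C(C)(C)C)C/C(C)=C\C/C(C)=C/S(=O)(=O)c1ccccc1
F2 | step 8 | methyl (2S,4Z,7E)-2-[(tert-butyldimethylsilyl)oxy]-4,7-dimethyl-8-(phenylsulfanyl)octa-4,7-dienoate | COC(=O)[C@@H](O[Si](C)(C)C(C)(C)C)C/C(C)=C\C/C(C)=C/Sc1ccccc1
F3 | step 16 | (3S,3aS,4S,6R,7S,8aR)-4-[(tert-butyldimethylsilyl)oxy]-6,7-epoxy-6,8a-dimethyl-3-(prop-1-en-2-yl)decahydroazulen-3-ol | C=C(C)[C@]1(O)CC[C@]2(C)C[C@@H]3O[C@]3(C)C[C@H](O[Si](C)(C)C(C)(C)C)[C@H]21
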